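**Retrosynthetic overview**
- Ring B carries CO2H at C1', OMe at C2', the depside oxygen at C4' and pentyl at C6', with C3' and C5' unsubstituted. It is a 4-hydroxy-2-methoxy-6-alkylbenzoate whose two oxygens differ. This pattern maps atom for atom onto a four-carbon diene (two oxygens on C1, one on C3) plus the two alkyne carbons of an octynoate.
- The last disconnection is the depside bond C(=O)–O(C4'). It gives a 2-O-benzyl ring A acid and a ring B phenol held as its benzyl ester. One hydrogenolysis removes both benzyl groups.
- The ring B phenol comes from a Diels–Alder reaction with aromatisation between 1,1-dimethoxy-3-(trimethylsilyloxy)buta-1,3-diene and benzyl oct-2-ynoate, which forms C1'–C2' and C5'–C6'.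
- The diene is made from acetyl chloride and 1,1-dichloroethene. Ring A is bought as olivetol, then formylated, 4-O-methylated, 2-O-benzylated and oxidised.
- Ring B is the only ring that is built (step 5). Ring A is carried through from olivetol.

Key step: step 5

Remark: the target has no stereocentre and no stereogenic double bond. The alkene geometry of the chloro(methoxy)enone passed through in step 2 is left open because it is lost in the same step.

**Route**

Step 1
Reactants: 1 acetyl chloride; 2 1,1-dichloroethene
Product: 4 4,4-dichlorobut-3-en-2-one, via 4,4,4-trichlorobutan-2-one 3 (not isolated)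
Conditions: AlCl3 (1.1 equiv), CH2Cl2, 0 °C to rt; ice/dilute HCl; steam distillation, then distillation under reduced pressure
Reagents that add atoms: none
Why: In this Friedel–Crafts-type (Kondakov) acylation of an alkene the acylium ion adds to the CH2 terminus, chloride caps the chlorine-stabilised cation to give 3, and 3 should lose HCl on heating to give the conjugated enone 4.

Step 2
Reactants: 4 4,4-dichlorobut-3-en-2-one
Product: 6 4,4-dimethoxybut-3-en-2-one, via 4-chloro-4-methoxybut-3-en-2-one 5 (not isolated)
Conditions: NaOMe (2.1 equiv), MeOH, 0 °C to rt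
Reagents that add atoms: sodium methoxide, [Na+].[O-]C
Why: Two successive conjugate addition–elimination reactions (vinylic substitution) at the β-carbon of the enone replace both chlorides by methoxide, and limiting the base should stop the reaction at the acyl ketene acetal.

Step 3
Reactants: 6 4,4-dimethoxybut-3-en-2-one
Product: 7 1,1-dimethoxy-3-(trimethylsilyloxy)buta-1,3-diene
Conditions: Me3SiCl, Et3N, ZnCl2 (cat.), toluene, 40 °C; filtration under N2, distillation under reduced pressure
Reagents that add atoms: chlorotrimethylsilane, C[Si](C)(C)Cl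
Why: This is a soft enolisation with O-silylation (silyl enol ether formation), and because only the methyl group of 6 carries enolisable hydrogens, a single cross-conjugated 2-silyloxydiene can form.

Step 4
Reactants: 8 oct-2-ynoic acid
Product: 9 benzyl oct-2-ynoate
Conditions: BnBr, K2CO3, DMF, rt
Reagents that add atoms: benzyl bromide, BrCc1ccccc1
Why: SN2 O-alkylation of the carboxylate needs no activation of the acid, so the conjugated alkyne meets neither a nucleophilic catalyst nor a strong base.

Step 5
Reactants: 7 1,1-dimethoxy-3-(trimethylsilyloxy)buta-1,3-diene; 9 benzyl oct-2-ynoate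
Product: 12 benzyl 4-hydroxy-2-methoxy-6-pentylbenzoate, via ketal cycloadduct 10 (not isolated), via aryl trimethylsilyl ether 11 (not isolated)
Conditions: 7 (2 equiv), concentrated in toluene, sealed tube, base-washed glass, 130 °C; then 1 M HCl, THF, rt
Reagents that add atoms: none
Why: The triply oxygenated diene 7 (high HOMO) and the ynoate 9 (low LUMO) should combine in a thermal, strongly asynchronous normal-electron-demand Diels–Alder reaction, in which the bond from the diene CH2 to the β-carbon (C5'–C6') runs ahead of the bond from the ketene acetal carbon to the α-carbon (C1'–C2'). Ring B closes as a six-membered carbocycle in an intermolecular (4+2) mode and gives the cyclohexa-1,4-diene 10, whose ketal carbon is the future C2'. A 1,4-elimination of methanol (methoxide from C2', a proton from the doubly allylic C5') aromatises 10 to 11, and dilute acid then cleaves the Si–O bond to free the C4' phenol. The closest known reaction type is the cycloaddition of 1,1-dialkoxy-3-silyloxybutadienes with propiolates and β-alkyl alkynoates, which gives 4-hydroxy-2-methoxybenzoates. No stereocentre is formed, since 10 carries only a CH2 and a symmetric ketal carbon as sp3 centres, so nothing needs to be controlled there. The only selectivity needed is regiochemical: all three oxygen donors of 7 push electron density to the CH2 terminus and the ester of 9 makes the pentyl-bearing β-carbon the electrophilic one, so OMe ends up ortho and OH para to the ester without any selective protection.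

Step 6
Reactants: 13 olivetol (5-pentylbenzene-1,3-diol)
Product: 15 2,4-dihydroxy-6-pentylbenzaldehyde, via aryl iminium chloride 14 (not isolated)
Conditions: POCl3, DMF, 0 °C to rt; then ice-water, rt
Reagents that add atoms: N,N-dimethylformamide, CN(C)C=O; water, O
Why: In the Vilsmeier–Haack formylation the chloroiminium ion attacks the ring carbon para to one hydroxyl and ortho to the other, the usual site for resorcinols of the orcinol type, and water hydrolyses iminium 14 to the aldehyde.

Step 7
Reactants: 15 2,4-dihydroxy-6-pentylbenzaldehyde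
Product: 16 2-hydroxy-4-methoxy-6-pentylbenzaldehyde
Conditions: MeI (1.05 equiv), K2CO3 (1.0 equiv), acetone, rt to reflux
Reagents that add atoms: iodomethane, CI
Why: In this chemoselective Williamson etherification the 4-hydroxyl is a free vinylogous acid and is deprotonated and methylated first, while the 2-hydroxyl is held in a hydrogen bond to the aldehyde.

Step 8
Reactants: 16 2-hydroxy-4-methoxy-6-pentylbenzaldehyde
Product: 17 2-(benzyloxy)-4-methoxy-6-pentylbenzaldehyde
Conditions: BnBr, K2CO3, DMF, 60 °C
Reagents that add atoms: benzyl bromide, BrCc1ccccc1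
Why: Williamson etherification in a dipolar aprotic solvent with excess base and gentle heating breaks the chelate and alkylates the only hydroxyl left.

Step 9
Reactants: 17 2-(benzyloxy)-4-methoxy-6-pentylbenzaldehyde
Product: 18 2-(benzyloxy)-4-methoxy-6-pentylbenzoic acid
Conditions: NaClO2, NaH2PO4, 2-methylbut-2-ene (large excess), t-BuOH/THF/H2O, rt
Reagents that add atoms: sodium chlorite, [Na+].[O-]Cl=O
Why: The Pinnick oxidation converts the hindered aryl aldehyde into the acid under mild buffered conditions that leave both ethers untouched, and the alkene scavenger traps hypochlorous acid before it can chlorinate the electron-rich ring.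

Step 10
Reactants: 18 2-(benzyloxy)-4-methoxy-6-pentylbenzoic acid; 12 benzyl 4-hydroxy-2-methoxy-6-pentylbenzoate
Product: 20 benzyl 4-{[2-(benzyloxy)-4-methoxy-6-pentylbenzoyl]oxy}-2-methoxy-6-pentylbenzoate, via mixed trifluoroacetic anhydride 19 (not isolated)
Conditions: (CF3CO)2O, toluene, 0 °C to rt
Reagents that add atoms: none
Why: In this mixed-anhydride esterification with trifluoroacetic anhydride, the standard depside coupling, the electron-rich aroyl group of 19 ionises easily despite its two ortho substituents and is transferred to the C4' hydroxyl, the only free hydroxyl of 12.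

Step 11
Reactants: 20 benzyl 4-{[2-(benzyloxy)-4-methoxy-6-pentylbenzoyl]oxy}-2-methoxy-6-pentylbenzoate
Product: 21 2'-O-methylperlatolic acid
Conditions: H2 (1 atm), 10% Pd/C, EtOAc, rt
Reagents that add atoms: none
Why: Catalytic hydrogenolysis cleaves the benzyl ether and the benzyl ester together under neutral conditions, and the non-nucleophilic solvent leaves the aryl ester of the depside and both methyl ethers intact.

**Compound list**
1 | acetyl chloride | CC(=O)Cl | starting material
2 | 1,1-dichloroethene | C=C(Cl)Cl | starting material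
3 | 4,4,4-trichlorobutan-2-one | CC(=O)CC(Cl)(Cl)Cl | intermediate
4 | 4,4-dichlorobut-3-en-2-one | CC(=O)C=C(Cl)Cl | intermediate
5 | 4-chloro-4-methoxybut-3-en-2-one (geometry open) | CC(=O)C=C(Cl)OC | intermediate
6 | 4,4-dimethoxybut-3-en-2-one | CC(=O)C=C(OC)OC | intermediate
7 | 1,1-dimethoxy-3-(trimethylsilyloxy)buta-1,3-diene | COC(OC)=CC(=C)O[Si](C)(C)C | intermediate
8 | oct-2-ynoic acid | CCCCCC#CC(=O)O | starting material
9 | benzyl oct-2-ynoate | CCCCCC#CC(=O)OCc1ccccc1 | intermediate
10 | benzyl 6,6-dimethoxy-2-pentyl-4-(trimethylsilyloxy)cyclohexa-1,4-diene-1-carboxylate | CCCCCC1=C(C(=O)OCc2ccccc2)C(OC)(OC)C=C(O[Si](C)(C)C)C1 | intermediate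
11 | benzyl 2-methoxy-6-pentyl-4-(trimethylsilyloxy)benzoate | CCCCCc1cc(O[Si](C)(C)C)cc(OC)c1C(=O)OCc1ccccc1 | intermediate
12 | benzyl 4-hydroxy-2-methoxy-6-pentylbenzoate | CCCCCc1cc(O)cc(OC)c1C(=O)OCc1ccccc1 | intermediate
13 | olivetol (5-pentylbenzene-1,3-diol) | CCCCCc1cc(O)cc(O)c1 | starting material
14 | [(2,4-dihydroxy-6-pentylphenyl)methylidene]dimethylammonium chloride | CCCCCc1cc(O)cc(O)c1C=[N+](C)C.[Cl-] | intermediate
15 | 2,4-dihydroxy-6-pentylbenzaldehyde | CCCCCc1cc(O)cc(O)c1C=O | intermediate
16 | 2-hydroxy-4-methoxy-6-pentylbenzaldehyde | CCCCCc1cc(OC)cc(O)c1C=O | intermediate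
17 | 2-(benzyloxy)-4-methoxy-6-pentylbenzaldehyde | CCCCCc1cc(OC)cc(OCc2ccccc2)c1C=O | intermediate
18 | 2-(benzyloxy)-4-methoxy-6-pentylbenzoic acid | CCCCCc1cc(OC)cc(OCc2ccccc2)c1C(=O)O | intermediate
19 | 2-(benzyloxy)-4-methoxy-6-pentylbenzoic trifluoroacetic anhydride | CCCCCc1cc(OC)cc(OCc2ccccc2)c1C(=O)OC(=O)C(F)(F)F | intermediate
20 | benzyl 4-{[2-(benzyloxy)-4-methoxy-6-pentylbenzoyl]oxy}-2-methoxy-6-pentylbenzoate | CCCCCc1cc(OC)cc(OCc2ccccc2)c1C(=O)Oc1cc(CCCCC)c(C(=O)OCc2ccccc2)c(OC)c1 | intermediate
21 | 2'-O-methylperlatolic acid | CCCCCc1cc(OC)cc(O)c1C(=O)Oc1cc(CCCCC)c(C(=O)O)c(OC)c1 | target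

**Step count**
- Total step count: 11.
- Longest linear sequence: 6 steps. One such sequence runs from olivetol through steps 6, 7, 8, 9, 10 and 11. The other, of equal length, runs from acetyl chloride through steps 1, 2, 3, 5, 10 and 11.

**Steps most likely to fail**

1. **Step 5.** The β-pentyl group slows the cycloaddition. Thermal decay of the diene by silyl migration, adventitious hydrolysis or polymerisation may then outrun it, and aromatisation may stall at the cyclohexadiene stage.

   The fallback gives up ring construction and differentiates the two oxygens on a ready-made arene. It sets out from 15 and comes back at 12.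
   - The unchelated 4-hydroxyl of 15 is masked selectively (MOMCl, i-Pr2NEt, CH2Cl2, 0 °C) to give 2-hydroxy-4-(methoxymethoxy)-6-pentylbenzaldehyde F1.
   - The chelated hydroxyl is methylated (MeI, K2CO3, DMF) to give 2-methoxy-4-(methoxymethoxy)-6-pentylbenzaldehyde F2.
   - Pinnick oxidation gives 2-methoxy-4-(methoxymethoxy)-6-pentylbenzoic acid F3.
   - Carboxylate alkylation (BnBr, K2CO3, DMF) gives benzyl 2-methoxy-4-(methoxymethoxy)-6-pentylbenzoate F4.
   - Catalytic HCl in MeOH removes the acetal to give 12. The doubly ortho-substituted benzyl ester should resist transesterification.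

2. **Step 10.** Acyl transfer from the doubly ortho-substituted acid may be slow. O-trifluoroacetylation of the phenol or acid-induced loss of the ortho benzyl ether could then compete.

   The fallback changes the protecting-group plan and the mode of activation. It sets out from 18 (with 12) and comes back at 21.
   - Hydrogenolysis of 18 (H2, Pd/C, EtOAc) gives 2-hydroxy-4-methoxy-6-pentylbenzoic acid F5. This acid is less crowded, and its chelated hydroxyl is a poor nucleophile.
   - Carbodiimide coupling of F5 with 12 (DCC, toluene, rt) gives benzyl 4-[(2-hydroxy-4-methoxy-6-pentylbenzoyl)oxy]-2-methoxy-6-pentylbenzoate F6.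
   - Hydrogenolysis of the single benzyl ester of F6 gives 21.

3. **Step 3.** Enolisation may be incomplete, and the trimethylsilyl enol ether may be hydrolysed or undergo acid-induced polymerisation during filtration and distillation.

   The fallback changes the silyl group to one that survives aqueous work-up and chromatography, and it adds a separate deprotection. It sets out from 6 and comes back at 12.
   - Treatment of 6 with t-BuMe2SiOTf and Et3N in Et2O at 0 °C gives 3-(tert-butyldimethylsilyloxy)-1,1-dimethoxybuta-1,3-diene F7.
   - Heating F7 with 9 as in step 5 gives benzyl 4-(tert-butyldimethylsilyloxy)-6,6-dimethoxy-2-pentylcyclohexa-1,4-diene-1-carboxylate F8. This loses methanol in the flask to give benzyl 4-(tert-butyldimethylsilyloxy)-2-methoxy-6-pentylbenzoate F9.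
   - Bu4NF in THF at 0 °C then frees the phenol 12.

**Further compounds**
F1 | step 5 | 2-hydroxy-4-(methoxymethoxy)-6-pentylbenzaldehyde | CCCCCc1cc(OCOC)cc(O)c1C=O
F2 | step 5 | 2-methoxy-4-(methoxymethoxy)-6-pentylbenzaldehyde | CCCCCc1cc(OCOC)cc(OC)c1C=O
F3 | step 5 | 2-methoxy-4-(methoxymethoxy)-6-pentylbenzoic acid | CCCCCc1cc(OCOC)cc(OC)c1C(=O)O
F4 | step 5 | benzyl 2-methoxy-4-(methoxymethoxy)-6-pentylbenzoate | CCCCCc1cc(OCOC)cc(OC)c1C(=O)OCc1ccccc1
F5 | step 10 | 2-hydroxy-4-methoxy-6-pentylbenzoic acid | CCCCCc1cc(OC)cc(O)c1C(=O)O
F6 | step 10 | benzyl 4-[(2-hydroxy-4-methoxy-6-pentylbenzoyl)oxy]-2-methoxy-6-pentylbenzoate | CCCCCc1cc(OC)cc(O)c1C(=O)Oc1cc(CCCCC)c(C(=O)OCc2ccccc2)c(OC)c1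
F7 | step 3 | 3-(tert-butyldimethylsilyloxy)-1,1-dimethoxybuta-1,3-diene | COC(OC)=CC(=C)O[Si](C)(C)C(C)(C)C
F8 | step 3 | benzyl 4-(tert-butyldimethylsilyloxy)-6,6-dimethoxy-2-pentylcyclohexa-1,4-diene-1-carboxylate | CCCCCC1=C(C(=O)OCc2ccccc2)C(OC)(OC)C=C(O[Si](C)(C)C(C)(C)C)C1
F9 | step 3 | benzyl 4-(tert-butyldimethylsilyloxy)-2-methoxy-6-pentylbenzoate | CCCCCc1cc(O[Si](C)(C)C(C)(C)C)cc(OC)c1C(=O)OCc1ccccc1
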